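**Retrosynthetic overview**

1. Feature: ring B is the pyran O–C1'–C10'–C11–C5''=C6'' fused to the vinylogous acid O=C4''–C5''=C6''–O of ring A. With a C10'=C11 bond it is a 2H-pyran, the retron of a Knoevenagel condensation/oxa-6π electrocyclisation between the ring-A triketone (nucleophilic at C5'') and a ring-C enal whose β-carbon is C1'. Locants: ring C = C1'(O,Me)–C2'–C3'–C4'(CMe2OH)–C5'=C6'–C7'(Me)–C8'–C9'–C10'; C11 = pyran CH2; ring A = C1''(acyl), C2''(OH), C3''(Me2), C4''(C=O), C5''(bears C11), C6''(O).
2. Last bonds: C10'–H and C11–H by hydrogen-atom-transfer hydrogenation of the pyran C10'=C11 bond, then desilylation; before that, C5''–C11 and O–C1' in the key step.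
3. Ring-C enal ⇐ ring-cis tetrasubstituted enoate ⇐ enol triflate of a ten-membered β-keto ester (C1'–CH3 by cuprate coupling) ⇐ C9'–C10' macro-alkylation of an acyclic iodo β-keto ester.
4. Acyclic chain: C7' from methyl hydrogen (R)-3-methylglutarate; C4' and the Z C5'=C6' bond from an auxiliary-controlled deconjugative allylation; C1'–C3' from allyl iodide, C10'/C11 from ethyl diazoacetate.
5. Ring order: ring A carbocycle (from phloroglucinol, steps 20–21), ring C (step 15), ring B (step 22).

Key step: step 22

Remark: ring-A positions carry doubly primed locants and ring-A compounds are drawn as one enol tautomer; 25 is carried as a C10' epimer mixture because C10' becomes sp2 in step 16; the C10'=C1' bond is ring-cis throughout (C2' and C9' on the same side; the E/Z labels in the names are CIP labels); methyl hydrogen (R)-3-methylglutarate is assumed to be commercially available in high enantiopurity.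

**Route**

Step 1
Reactants: 1 (R)-4-benzyl-2-oxazolidinone; 2 bromoacetyl bromide
Product: 4 (R)-4-benzyl-3-(bromoacetyl)oxazolidin-2-one, via lithium oxazolidinide 3 (not isolated)
Conditions: n-BuLi, THF, −78 °C; then 2, −78 → 0 °C
Reagents that add atoms: none
Why: N-acylation of the lithiated oxazolidinone occurs at the acyl bromide, which is far more electrophilic than the bromomethyl carbon, and leaves the auxiliary stereocentre untouched.

Step 2
Reactants: 4 (R)-4-benzyl-3-(bromoacetyl)oxazolidin-2-one
Product: 5 diethyl {2-[(R)-4-benzyl-2-oxooxazolidin-3-yl]-2-oxoethyl}phosphonate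
Conditions: P(OEt)3 (neat), 60 °C
Reagents that add atoms: triethyl phosphite, CCOP(OCC)OCC
Why: Michaelis–Arbuzov reaction of the activated α-bromo imide gives the phosphonoacetyl imide with loss of bromoethane.

Step 3
Reactants: 6 methyl hydrogen (R)-3-methylglutarate
Product: 8 (S)-4-methyloxan-2-one, via hydroxy acid 7 (not isolated)
Conditions: LiBH4, THF, 0 → 50 °C; then 2 M HCl, rt
Reagents that add atoms: none
Why: Chemoselective borohydride reduction: LiBH4 reduces the methyl ester while the carboxylate formed in the flask is inert, and acidification lactonises the hydroxy acid without touching the methyl-bearing stereocentre (the later C7').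

Step 4
Reactants: 8 (S)-4-methyloxan-2-one
Product: 10 methyl (R)-5-chloro-3-methylpentanoate, via acid chloride 9 (not isolated)
Conditions: SOCl2, ZnCl2 (cat.), 60 °C; then MeOH, 0 °C → rt
Reagents that add atoms: thionyl chloride, O=S(Cl)Cl; methanol, CO
Why: ZnCl2-assisted ring opening of the δ-lactone by thionyl chloride (SN2 attack of chloride at the primary O–CH2 carbon) and methanolysis of the acyl chloride give the ω-chloro ester, both reacting carbons being remote from the stereocentre.

Step 5
Reactants: 10 methyl (R)-5-chloro-3-methylpentanoate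
Product: 11 (R)-5-chloro-3-methylpentanal
Conditions: iBu2AlH, CH2Cl2, −78 °C; Rochelle salt work-up
Reagents that add atoms: none
Why: Partial ester reduction with iBu2AlH at low temperature stops at the aluminium hemiacetal, which releases the aldehyde on work-up.

Step 6
Reactants: 11 (R)-5-chloro-3-methylpentanal; 5 diethyl {2-[(R)-4-benzyl-2-oxooxazolidin-3-yl]-2-oxoethyl}phosphonate
Product: 12 (R)-4-benzyl-3-[(2E,5R)-7-chloro-5-methylhept-2-enoyl]oxazolidin-2-one
Conditions: LiCl, iPr2NEt, MeCN, rt
Reagents that add atoms: none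
Why: Horner–Wadsworth–Emmons olefination under LiCl/amine conditions is mild enough for the enolisable aldehyde and gives the E-enoyl imide.

Step 7
Reactants: 12 (R)-4-benzyl-3-[(2E,5R)-7-chloro-5-methylhept-2-enoyl]oxazolidin-2-one; 13 allyl iodide
Product: 15 (R)-4-benzyl-3-[(2R,3Z,5S)-2-allyl-7-chloro-5-methylhept-3-enoyl]oxazolidin-2-one, via sodium dienolate 14 (not isolated)
Conditions: NaN(SiMe3)2, THF, −78 °C; then 13, −78 → −45 °C
Reagents that add atoms: none
Why: Auxiliary-controlled deconjugative α-alkylation of an N-enoyl oxazolidinone: γ-deprotonation of the s-cis imide gives the chelated Z(O)-dienolate with a Z C5'=C6' bond (syn effect of the γ-substituent), and allyl iodide attacks C4' anti to the benzyl group of the (R)-auxiliary, which should set the 4'R centre; the primary chloride is inert at this temperature.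

Step 8
Reactants: 15 (R)-4-benzyl-3-[(2R,3Z,5S)-2-allyl-7-chloro-5-methylhept-3-enoyl]oxazolidin-2-one
Product: 16 methyl (2R,3Z,5S)-2-allyl-7-chloro-5-methylhept-3-enoate
Conditions: MeOMgBr (from MeMgBr, MeOH), MeOH/CH2Cl2, 0 °C
Reagents that add atoms: bromomagnesium methoxide, CO[Mg]Br
Why: Transesterification of the imide with bromomagnesium methoxide attacks the exocyclic carbonyl under nearly neutral conditions, so the doubly activated C4'–H should be neither epimerised nor moved into conjugation, and the auxiliary is recovered.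

Step 9
Reactants: 16 methyl (2R,3Z,5S)-2-allyl-7-chloro-5-methylhept-3-enoate
Product: 17 (3R,4Z,6S)-3-allyl-8-chloro-2,6-dimethyloct-4-en-2-ol
Conditions: MeMgBr, CeCl3, THF, −78 → 0 °C
Reagents that add atoms: methylmagnesium bromide, C[Mg]Br
Why: Double addition of the organocerium reagent (Grignard addition to an ester) builds the C4' dimethylcarbinol, the weakly basic cerium reagent suppressing enolisation at C4'.

Step 10
Reactants: 17 (3R,4Z,6S)-3-allyl-8-chloro-2,6-dimethyloct-4-en-2-ol
Product: 18 {[(3R,4Z,6S)-3-allyl-8-chloro-2,6-dimethyloct-4-en-2-yl]oxy}triethylsilane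
Conditions: Et3SiOTf, 2,6-lutidine, CH2Cl2, −78 → 0 °C
Reagents that add atoms: triethylsilyl trifluoromethanesulfonate, CC[Si](CC)(CC)OS(=O)(=O)C(F)(F)F
Why: Silylation of the hindered tertiary alcohol with the silyl triflate protects it against lactol formation with the later C1' aldehyde and against oxa-Michael addition in the key step.

Step 11
Reactants: 18 {[(3R,4Z,6S)-3-allyl-8-chloro-2,6-dimethyloct-4-en-2-yl]oxy}triethylsilane
Product: 20 (4R,5Z,7S)-9-chloro-7-methyl-4-[2-(triethylsilyloxy)propan-2-yl]non-5-en-1-ol, via alkylborane 19 (not isolated)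
Conditions: 9-BBN, THF, 0 °C → rt; then NaOH, H2O2, 0 °C
Reagents that add atoms: hydrogen peroxide, OO
Why: Hydroboration–oxidation with 9-BBN adds anti-Markovnikov to the monosubstituted alkene only, leaving the hindered Z-1,2-disubstituted C5'=C6' bond, and cold alkaline peroxide oxidises the C–B bond without displacing the primary chloride.

Step 12
Reactants: 20 (4R,5Z,7S)-9-chloro-7-methyl-4-[2-(triethylsilyloxy)propan-2-yl]non-5-en-1-ol
Product: 21 (4R,5Z,7S)-9-chloro-7-methyl-4-[2-(triethylsilyloxy)propan-2-yl]non-5-enal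
Conditions: Dess–Martin periodinane, NaHCO3, CH2Cl2, 0 °C → rt
Reagents that add atoms: none
Why: Buffered Dess–Martin oxidation gives the C1' aldehyde without loss of the silyl ether or alkene isomerisation.

Step 13
Reactants: 21 (4R,5Z,7S)-9-chloro-7-methyl-4-[2-(triethylsilyloxy)propan-2-yl]non-5-enal; 22 ethyl diazoacetate
Product: 23 ethyl (6R,7Z,9S)-11-chloro-9-methyl-3-oxo-6-[2-(triethylsilyloxy)propan-2-yl]undec-7-enoate
Conditions: SnCl2 (cat.), CH2Cl2, rt
Reagents that add atoms: none
Why: Roskamp reaction: Lewis-acid-promoted addition of the diazo ester to the aldehyde, 1,2-hydride shift and loss of N2 give the β-keto ester (C1' ketone, C10' methylene, C11 ester) under conditions that spare the silyl ether and the chloride.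

Step 14
Reactants: 23 ethyl (6R,7Z,9S)-11-chloro-9-methyl-3-oxo-6-[2-(triethylsilyloxy)propan-2-yl]undec-7-enoate
Product: 24 ethyl (6R,7Z,9S)-11-iodo-9-methyl-3-oxo-6-[2-(triethylsilyloxy)propan-2-yl]undec-7-enoate
Conditions: NaI, 2-butanone, reflux
Reagents that add atoms: sodium iodide, [Na+].[I-]
Why: Finkelstein exchange (SN2, driven by precipitation of NaCl) converts the robust chloride carried since step 4 into the iodide needed for ring closure.

Step 15
Reactants: 24 ethyl (6R,7Z,9S)-11-iodo-9-methyl-3-oxo-6-[2-(triethylsilyloxy)propan-2-yl]undec-7-enoate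
Product: 25 ethyl (5R,6Z,8S)-8-methyl-2-oxo-5-[2-(triethylsilyloxy)propan-2-yl]cyclodec-6-ene-1-carboxylate (C10' epimers)
Conditions: Cs2CO3, MeCN, 60 °C, slow addition to high dilution
Reagents that add atoms: none
Why: Intramolecular C-alkylation of the caesium enolate of the β-keto ester (macrocyclisation by 10-exo-tet SN2 at the primary iodide) forms C9'–C10' and closes ring C, the Z C5'=C6' bond and the C4'/C7' branches lowering the entropic and transannular cost of the ten-membered ring.

Step 16
Reactants: 25 ethyl (5R,6Z,8S)-8-methyl-2-oxo-5-[2-(triethylsilyloxy)propan-2-yl]cyclodec-6-ene-1-carboxylate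
Product: 27 ethyl (1Z,5R,6Z,8S)-8-methyl-5-[2-(triethylsilyloxy)propan-2-yl]-2-(trifluoromethylsulfonyloxy)cyclodeca-1,6-diene-1-carboxylate, via sodium enolate 26 (not isolated)
Conditions: NaH, THF, 0 °C; then PhNTf2, 0 °C → rt
Reagents that add atoms: N-phenylbis(trifluoromethanesulfonimide), O=S(=O)(N(c1ccccc1)S(=O)(=O)C(F)(F)F)C(F)(F)F
Why: O-Triflation of the chelated sodium enolate of the β-keto ester gives the enol triflate with O–Tf cis to the ester, which in the ten-membered ring is the less strained ring-cis alkene.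

Step 17
Reactants: 27 ethyl (1Z,5R,6Z,8S)-8-methyl-5-[2-(triethylsilyloxy)propan-2-yl]-2-(trifluoromethylsulfonyloxy)cyclodeca-1,6-diene-1-carboxylate
Product: 28 ethyl (1E,5R,6Z,8S)-2,8-dimethyl-5-[2-(triethylsilyloxy)propan-2-yl]cyclodeca-1,6-diene-1-carboxylate (ring-cis)
Conditions: Me2CuLi (from CuI, MeLi), Et2O, −78 → −20 °C
Reagents that add atoms: lithium dimethylcuprate, [Li+].C[Cu-]C
Why: Cuprate coupling of a β-triflyloxy enoate (addition–elimination with retention of alkene geometry) installs the C1' methyl group and gives the tetrasubstituted enoate.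

Step 18
Reactants: 28 ethyl (1E,5R,6Z,8S)-2,8-dimethyl-5-[2-(triethylsilyloxy)propan-2-yl]cyclodeca-1,6-diene-1-carboxylate
Product: 29 {(1E,5R,6Z,8S)-2,8-dimethyl-5-[2-(triethylsilyloxy)propan-2-yl]cyclodeca-1,6-dien-1-yl}methanol
Conditions: iBu2AlH, CH2Cl2, −78 °C
Reagents that add atoms: none
Why: Hydride reduction of the conjugated ester by 1,2-addition gives the allylic alcohol without touching the alkenes or the silyl ether.

Step 19
Reactants: 29 {(1E,5R,6Z,8S)-2,8-dimethyl-5-[2-(triethylsilyloxy)propan-2-yl]cyclodeca-1,6-dien-1-yl}methanol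
Product: 30 (1E,5R,6Z,8S)-2,8-dimethyl-5-[2-(triethylsilyloxy)propan-2-yl]cyclodeca-1,6-diene-1-carbaldehyde (ring-C enal)
Conditions: Dess–Martin periodinane, NaHCO3, CH2Cl2, 0 °C
Reagents that add atoms: none
Why: Dess–Martin oxidation of the allylic alcohol gives the tetrasubstituted enal without isomerising the ring-cis C10'=C1' bond.

Step 20
Reactants: 31 phloroglucinol; 32 isobutyryl chloride
Product: 33 2-methyl-1-(2,4,6-trihydroxyphenyl)propan-1-one
Conditions: AlCl3, PhNO2, 60 °C
Reagents that add atoms: none
Why: Friedel–Crafts acylation of the electron-rich ring stops at the monoketone because the first acyl group deactivates the ring.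

Step 21
Reactants: 33 2-methyl-1-(2,4,6-trihydroxyphenyl)propan-1-one; 34 methyl iodide
Product: 36 2-isobutyryl-4,4-dimethylcyclohexane-1,3,5-trione (ring-A triketone; C2'' enol drawn), via monomethyl phenol 35 (not isolated)
Conditions: NaOMe, MeOH, 0 °C → rt; MeI (2 equiv. in all)
Reagents that add atoms: methyl iodide (the second equivalent of compound 34), CI
Why: Dearomatising double C-alkylation of the phenolate: the first equivalent of methyl iodide methylates a ring CH to give 35, and the second methylates the same, by then methyl-bearing carbon of its phenolate, so that the ring loses aromaticity and the gem-dimethyl triketone forms, which should be separable from under- and over-methylated congeners.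

Step 22
Reactants: 30 ring-C enal; 36 ring-A triketone
Product: 38 tricyclic 2H-pyran (1'R,4'R,7'S; C10'=C11; triethylsilyl ether), via 1-oxatriene 37 (not isolated)
Conditions: ethylenediammonium diacetate, 4 Å MS, toluene, 90 °C
Reagents that add atoms: none
Why: The diammonium acetate converts the enal into an iminium ion that is attacked by C5'' of the triketone, the only carbon flanked by two ring carbonyls, and loss of the amine gives alkylidene triketone 37, a 1-oxatriene (C6''=O, C5''=C11, C10'=C1'). This closes thermally by a disrotatory oxa-6π electrocyclisation that forms O–C1' and ring B as a six-membered 2H-pyran; the closest known reaction is the Knoevenagel/oxa-6π (formal [3+3]) annulation of cyclic 1,3-diones with β,β-disubstituted enals. The new quaternary centre C1' is not set kinetically: the electrocyclisation is reversible, so the C1' ratio is thermodynamic and is governed by how the ten-membered ring, fixed by C4', C7' and the Z alkene, accommodates the C1' methyl group and the pyran oxygen. The step needs closure through the C6'' oxygen and not the C4'' oxygen; both pyrans interconvert through 37, the C6''-closed isomer keeps the hydrogen-bonded acyl-enol at C1''/C2'' and leaves the C4'' ketone beside the gem-dimethyl carbon, and the unwanted isomer can be recycled by reheating. No carbocation is formed, so the transannular Z alkene and the tertiary silyl ether are not at risk, and the fully substituted C1' should make the closed 2H-pyran the resting form.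

Step 23
Reactants: 38 tricyclic 2H-pyran
Product: 39 triethylsilyl ether of the target (1'R,4'R,7'S,10'S)
Conditions: Mn(dpm)3 (cat.), PhSiH3, tBuOOH, iPrOH, rt
Reagents that add atoms: none
Why: Metal-hydride hydrogen-atom-transfer hydrogenation: the hydrogen atom adds to C10', the terminus of the conjugated C10'=C11–C5''=C6'' dienyl ether, to give a C11 radical delocalised into the C5''=C6'' enol ether, while the isolated Z-1,2-disubstituted alkene is a poor acceptor; approach to C10' is expected anti to the C1' methyl group, on the face left open when C9' folds toward the methyl side as in the trans-fused product, which should set the 10'S centre.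

Step 24
Reactants: 39 triethylsilyl ether of the target
Product: 40 CNP0564661.1 (target)
Conditions: HF·pyridine, THF, 0 °C → rt
Reagents that add atoms: none
Why: Fluoride cleavage of the tertiary triethylsilyl ether under buffered conditions leaves the vinylogous acid, the tertiary O–C1' ether and the Z alkene untouched.

**Compound list**

1 | (R)-4-benzyl-2-oxazolidinone | O=C1N[C@H](Cc2ccccc2)CO1 | starting material
2 | bromoacetyl bromide | BrCC(Br)=O | starting material
3 | lithium (R)-4-benzyl-2-oxooxazolidin-3-ide | [Li+].O=C1[N-][C@H](Cc2ccccc2)CO1 | intermediate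
4 | (R)-4-benzyl-3-(bromoacetyl)oxazolidin-2-one | BrCC(=O)N1[C@H](Cc2ccccc2)COC1=O | intermediate
5 | diethyl {2-[(R)-4-benzyl-2-oxooxazolidin-3-yl]-2-oxoethyl}phosphonate | CCOP(=O)(CC(=O)N1[C@H](Cc2ccccc2)COC1=O)OCC | intermediate
6 | methyl hydrogen (R)-3-methylglutarate | COC(=O)C[C@H](C)CC(=O)O | starting material
7 | (S)-5-hydroxy-3-methylpentanoic acid | OCC[C@H](C)CC(=O)O | intermediate
8 | (S)-4-methyloxan-2-one | O=C1C[C@@H](C)CCO1 | intermediate
9 | (S)-5-chloro-3-methylpentanoyl chloride | O=C(Cl)C[C@@H](C)CCCl | intermediate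
10 | methyl (R)-5-chloro-3-methylpentanoate | COC(=O)C[C@@H](C)CCCl | intermediate
11 | (R)-5-chloro-3-methylpentanal | O=CC[C@@H](C)CCCl | intermediate
12 | (R)-4-benzyl-3-[(2E,5R)-7-chloro-5-methylhept-2-enoyl]oxazolidin-2-one | O=C(/C=C/C[C@@H](C)CCCl)N1[C@H](Cc2ccccc2)COC1=O | intermediate
13 | allyl iodide | C=CCI | starting material
14 | sodium Z(O)-dienolate of 12 (Z C5'=C6') | [Na+].[O-]/C(=C\C=C/[C@@H](C)CCCl)N1[C@H](Cc2ccccc2)COC1=O | intermediate
15 | (R)-4-benzyl-3-[(2R,3Z,5S)-2-allyl-7-chloro-5-methylhept-3-enoyl]oxazolidin-2-one | C=CC[C@H](/C=C\[C@@H](C)CCCl)C(=O)N1[C@H](Cc2ccccc2)COC1=O | intermediate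
16 | methyl (2R,3Z,5S)-2-allyl-7-chloro-5-methylhept-3-enoate | C=CC[C@H](/C=C\[C@@H](C)CCCl)C(=O)OC | intermediate
17 | (3R,4Z,6S)-3-allyl-8-chloro-2,6-dimethyloct-4-en-2-ol | C=CC[C@H](/C=C\[C@@H](C)CCCl)C(C)(C)O | intermediate
18 | {[(3R,4Z,6S)-3-allyl-8-chloro-2,6-dimethyloct-4-en-2-yl]oxy}triethylsilane | C=CC[C@H](/C=C\[C@@H](C)CCCl)C(C)(C)O[Si](CC)(CC)CC | intermediate
19 | B-alkyl-9-borabicyclo[3.3.1]nonane from 18 (boron on C1') | C(CC[C@H](/C=C\[C@@H](C)CCCl)C(C)(C)O[Si](CC)(CC)CC)B1C2CCCC1CCC2 | intermediate
20 | (4R,5Z,7S)-9-chloro-7-methyl-4-[2-(triethylsilyloxy)propan-2-yl]non-5-en-1-ol | OCCC[C@H](/C=C\[C@@H](C)CCCl)C(C)(C)O[Si](CC)(CC)CC | intermediate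
21 | (4R,5Z,7S)-9-chloro-7-methyl-4-[2-(triethylsilyloxy)propan-2-yl]non-5-enal | O=CCC[C@H](/C=C\[C@@H](C)CCCl)C(C)(C)O[Si](CC)(CC)CC | intermediate
22 | ethyl diazoacetate | CCOC(=O)C=[N+]=[N-] | starting material
23 | ethyl (6R,7Z,9S)-11-chloro-9-methyl-3-oxo-6-[2-(triethylsilyloxy)propan-2-yl]undec-7-enoate | CCOC(=O)CC(=O)CC[C@H](/C=C\[C@@H](C)CCCl)C(C)(C)O[Si](CC)(CC)CC | intermediate
24 | ethyl (6R,7Z,9S)-11-iodo-9-methyl-3-oxo-6-[2-(triethylsilyloxy)propan-2-yl]undec-7-enoate | CCOC(=O)CC(=O)CC[C@H](/C=C\[C@@H](C)CCI)C(C)(C)O[Si](CC)(CC)CC | intermediate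
25 | ethyl (5R,6Z,8S)-8-methyl-2-oxo-5-[2-(triethylsilyloxy)propan-2-yl]cyclodec-6-ene-1-carboxylate (C1' ketone, C10' ester, C10' epimers) | O=C1CC[C@@H](C(C)(C)O[Si](CC)(CC)CC)/C=C\[C@@H](C)CCC1C(=O)OCC | intermediate
26 | sodium enolate of 25 (O–Na cis to ester) | C1C[C@@H](C(C)(C)O[Si](CC)(CC)CC)/C=C\[C@@H](C)CC/C(C(=O)OCC)=C1/[O-].[Na+] | intermediate
27 | ethyl (1Z,5R,6Z,8S)-8-methyl-5-[2-(triethylsilyloxy)propan-2-yl]-2-(trifluoromethylsulfonyloxy)cyclodeca-1,6-diene-1-carboxylate | C1C[C@@H](C(C)(C)O[Si](CC)(CC)CC)/C=C\[C@@H](C)CC/C(C(=O)OCC)=C1/OS(=O)(=O)C(F)(F)F | intermediate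
28 | ethyl (1E,5R,6Z,8S)-2,8-dimethyl-5-[2-(triethylsilyloxy)propan-2-yl]cyclodeca-1,6-diene-1-carboxylate | C1C[C@@H](C(C)(C)O[Si](CC)(CC)CC)/C=C\[C@@H](C)CC/C(C(=O)OCC)=C1/C | intermediate
29 | {(1E,5R,6Z,8S)-2,8-dimethyl-5-[2-(triethylsilyloxy)propan-2-yl]cyclodeca-1,6-dien-1-yl}methanol | C1C[C@@H](C(C)(C)O[Si](CC)(CC)CC)/C=C\[C@@H](C)CC/C(CO)=C1/C | intermediate
30 | (1E,5R,6Z,8S)-2,8-dimethyl-5-[2-(triethylsilyloxy)propan-2-yl]cyclodeca-1,6-diene-1-carbaldehyde | C1C[C@@H](C(C)(C)O[Si](CC)(CC)CC)/C=C\[C@@H](C)CC/C(C=O)=C1/C | intermediate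
31 | phloroglucinol | Oc1cc(O)cc(O)c1 | starting material
32 | isobutyryl chloride | CC(C)C(Cl)=O | starting material
33 | 2-methyl-1-(2,4,6-trihydroxyphenyl)propan-1-one | CC(C)C(=O)c1c(O)cc(O)cc1O | intermediate
34 | methyl iodide | CI | starting material
35 | 2-methyl-1-(2,4,6-trihydroxy-3-methylphenyl)propan-1-one | CC(C)C(=O)c1c(O)cc(O)c(C)c1O | intermediate
36 | 2-isobutyryl-4,4-dimethylcyclohexane-1,3,5-trione (C2'' enol) | CC(C)C(=O)C1=C(O)C(C)(C)C(=O)CC1=O | intermediate
37 | 1-oxatriene (C5''=C11H–C10'=C1' alkylidene triketone) | C1C[C@@H](C(C)(C)O[Si](CC)(CC)CC)/C=C\[C@@H](C)CC/C(C=C2C(=O)C(C)(C)C(O)=C(C(=O)C(C)C)C2=O)=C1/C | intermediate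
38 | tricyclic 2H-pyran (1'R,4'R,7'S; C10'=C11; triethylsilyl ether) | CC(C)C(=O)C1=C(O)C(C)(C)C(=O)C2=C1O[C@]1(C)CC[C@@H](C(C)(C)O[Si](CC)(CC)CC)/C=C\[C@@H](C)CCC1=C2 | intermediate
39 | triethylsilyl ether of the target (1'R,4'R,7'S,10'S) | CC(C)C(=O)C1=C(O)C(C)(C)C(=O)C2=C1O[C@]1(C)CC[C@@H](C(C)(C)O[Si](CC)(CC)CC)/C=C\[C@@H](C)CC[C@H]1C2 | intermediate
40 | CNP0564661.1 | CC(C)C(=O)C1=C(O)C(C)(C)C(=O)C2=C1O[C@]1(C)CC[C@@H](C(C)(C)O)/C=C\[C@@H](C)CC[C@H]1C2 | target

**Step count**

Total: 24 steps. Longest linear sequence: 20 steps (6 → 40 through steps 3–19 and 22–24).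

**Steps most likely to fail**

Step 22 (key step). The fully substituted enal may form the iminium ion and condense too slowly, so that enal or triketone decomposes before ring closure. The equilibrium may also hold a large share of the pyran closed through the C4'' oxygen or of the C1' epimer. Fallback, setting out from allylic alcohol 29 and triketone 36 and returning at pyran 38: 29 is converted with methyl chloroformate and pyridine into the allylic methyl carbonate F4. Tsuji–Trost allylation of 36 with F4 (Pd(PPh3)4, THF, rt) forms C5''–C11 at the unhindered CH2 terminus of the allyl unit and gives the C-allylated triketone F5. Dehydrogenation of F5 with DDQ (dioxane, rt) removes hydride from C11 and generates oxatriene 37, which electrocyclises to 38. The bonds and the ring closure are the same; only the condensation of the hindered aldehyde is avoided, and the thermodynamic pyran ratio is still handled by separation and reheating.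

Step 15. O-alkylation of the ambident enolate (to an unstrained twelve-membered enol ether) or intermolecular alkylation may outrun closure of the strained ten-membered carbocycle. Fallback, setting out from chloride 18 and returning at enoate 28: Finkelstein exchange (NaI, acetone, reflux) gives the iodide F1. The lithium dienolate of ethyl 3-methylbut-2-enoate (LiN(iPr)2, DMPU, THF, −78 °C) is alkylated at its α-carbon by F1 (intermolecular deconjugative alkylation) to give the isopropenyl ester F2, which carries C10', C11, C1' and the C1' methyl group. Ring-closing metathesis of the allyl and isopropenyl groups (RuCl2(H2IMes)(=CH–C6H4-2-OiPr), the second-generation Hoveyda–Grubbs catalyst, toluene, 80 °C, high dilution) closes ring C at C1'=C2' as the β,γ-unsaturated ester F3, with loss of the terminal allyl carbon. Equilibration with NaOEt in EtOH moves the double bond into conjugation and gives 28.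

Step 23. The hydrogen atom may be delivered to C10' on the methyl face (cis ring fusion), the chelating acyl-enol of ring A may strip ligands from manganese and stall turnover, or the Z alkene may be reduced as well. Fallback, setting out from 38 and returning at 39: hydrogenation over palladium on carbon (H2, 1 atm, EtOAc, 0 °C, stopped after one equivalent). This replaces stepwise radical transfer by syn addition of H2 from a surface, which binds the conjugated dienyl ether more strongly than the buried Z alkene and selects the face of the whole ring-A/ring-B plate. No new compound is formed (F0).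

**Further compounds**

F1 | step 15 | {[(3R,4Z,6S)-3-allyl-8-iodo-2,6-dimethyloct-4-en-2-yl]oxy}triethylsilane | C=CC[C@H](/C=C\[C@@H](C)CCI)C(C)(C)O[Si](CC)(CC)CC
F2 | step 15 | ethyl (5S,6Z,8R)-8-allyl-5,9-dimethyl-2-(prop-1-en-2-yl)-9-(triethylsilyloxy)dec-6-enoate (C2 epimers) | C=CC[C@H](/C=C\[C@@H](C)CCC(C(=O)OCC)C(C)=C)C(C)(C)O[Si](CC)(CC)CC
F3 | step 15 | ethyl (2Z,5R,6Z,8S)-2,8-dimethyl-5-[2-(triethylsilyloxy)propan-2-yl]cyclodeca-2,6-diene-1-carboxylate (C1 epimers) | C/C1=C/C[C@@H](C(C)(C)O[Si](CC)(CC)CC)/C=C\[C@@H](C)CCC1C(=O)OCC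
F4 | step 22 | {(1E,5R,6Z,8S)-2,8-dimethyl-5-[2-(triethylsilyloxy)propan-2-yl]cyclodeca-1,6-dien-1-yl}methyl methyl carbonate | C1C[C@@H](C(C)(C)O[Si](CC)(CC)CC)/C=C\[C@@H](C)CC/C(COC(=O)OC)=C1/C
F5 | step 22 | 2-isobutyryl-4,4-dimethyl-6-({(1E,5R,6Z,8S)-2,8-dimethyl-5-[2-(triethylsilyloxy)propan-2-yl]cyclodeca-1,6-dien-1-yl}methyl)cyclohexane-1,3,5-trione (enol form) | C1C[C@@H](C(C)(C)O[Si](CC)(CC)CC)/C=C\[C@@H](C)CC/C(CC2C(=O)C(C)(C)C(O)=C(C(=O)C(C)C)C2=O)=C1/C
F0 | step 23 | none | none
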